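**Strategy.** Everything rests on disconnecting the C3–C4 bond of ring C. In the target, C3 carries the methoxy oxygen and its neighbour C4 the pyranone carbonyl oxygen; two vicinal C–O carbons of this kind can be traced back to a 1,2-diol. A SmI2 pinacol coupling of two aldehyde carbons therefore forges C3–C4 and closes ring C in one operation, giving a flavan-3,4-diol whose stereocentres are all erased when the ring is oxidised and aromatised. The cyclisation substrate is a dialdehyde: a 3,4-dimethoxybenzaldehyde (ring A) whose 2-oxygen (O1) is linked through C2 to an α-aryl acetaldehyde carrying ring B, with the 3'-phenol benzyl-protected so that only the 3-hydroxyl is later free for methylation.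

Key step: step 7

Remark on the chemistry: the target is achiral, so every intermediate with a stereocentre is carried as a racemate or a mixture of diastereomers. Both acids are taken as purchased materials.

**Step 1**
Reactants: 1 2-hydroxy-3,4-dimethoxybenzoic acid
Product: 2 methyl 2-hydroxy-3,4-dimethoxybenzoate
Conditions: MeOH, H2SO4 (cat.), reflux
Reagents that add atoms: methanol, CO
Why: Fischer esterification in excess methanol converts the acid to its methyl ester while the hydrogen-bonded ortho phenol stays untouched.

**Step 2**
Reactants: 3 [3-(benzyloxy)-4-methoxyphenyl]acetic acid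
Product: 4 methyl [3-(benzyloxy)-4-methoxyphenyl]acetate
Conditions: MeOH, H2SO4 (cat.), reflux
Reagents that add atoms: methanol, CO
Why: Fischer esterification of an unhindered arylacetic acid is routine, and a benzyl aryl ether tolerates catalytic acid in methanol.

**Step 3**
Reactants: 4 methyl [3-(benzyloxy)-4-methoxyphenyl]acetate
Product: 5 methyl 2-[3-(benzyloxy)-4-methoxyphenyl]-2-diazoacetate
Conditions: p-ABSA, DBU, MeCN, 0 °C → rt
Reagents that add atoms: 4-acetamidobenzenesulfonyl azide (p-ABSA), CC(=O)Nc1ccc(cc1)S(=O)(=O)N=[N+]=[N-]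
Why: Regitz diazo transfer, in which DBU deprotonates the doubly activated benzylic methylene and the enolate takes the diazo unit from the sulfonyl azide, is the standard preparation of aryl diazoacetates.

**Step 4**
Reactants: 5 methyl 2-[3-(benzyloxy)-4-methoxyphenyl]-2-diazoacetate; 2 methyl 2-hydroxy-3,4-dimethoxybenzoate
Product: 6 racemic methyl 2-{1-[3-(benzyloxy)-4-methoxyphenyl]-2-methoxy-2-oxoethoxy}-3,4-dimethoxybenzoate
Conditions: Rh2(OAc)4 (1 mol %), CH2Cl2, 40 °C, slow addition of 5 to 2 (1.3 equiv)
Reagents that add atoms: none
Why: Rhodium-carbenoid O–H insertion (loss of N2, attack of the phenol oxygen on the donor–acceptor carbenoid, proton shift) builds the O1–C2 ether under neutral conditions that exclude base-induced Dieckmann closure; the new centre (future C2) forms as a racemate with the achiral catalyst and needs no control because it becomes sp2 in step 8.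

**Step 5**
Reactants: 6 racemic methyl 2-{1-[3-(benzyloxy)-4-methoxyphenyl]-2-methoxy-2-oxoethoxy}-3,4-dimethoxybenzoate
Product: 7 racemic 2-[3-(benzyloxy)-4-methoxyphenyl]-2-[6-(hydroxymethyl)-2,3-dimethoxyphenoxy]ethan-1-ol
Conditions: LiAlH4, THF, 0 °C → rt; Rochelle salt work-up
Reagents that add atoms: none
Why: Hydride reduction with LiAlH4 takes both the aryl ester and the α-aryloxy ester to primary alcohols, while the aryl methyl ethers, the diaryl-type ether link and the benzyl ether are inert.

**Step 6**
Reactants: 7 racemic 2-[3-(benzyloxy)-4-methoxyphenyl]-2-[6-(hydroxymethyl)-2,3-dimethoxyphenoxy]ethan-1-ol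
Product: 8 racemic 2-{1-[3-(benzyloxy)-4-methoxyphenyl]-2-oxoethoxy}-3,4-dimethoxybenzaldehyde
Conditions: Dess–Martin periodinane (3 equiv), CH2Cl2, 0 °C → rt; crude product used at once
Reagents that add atoms: none
Why: Dess–Martin oxidation converts both primary alcohols to aldehydes without any amine base, which should keep the enolisable α-aryl-α-aryloxy aldehyde from adding in aldol fashion to the neighbouring aryl aldehyde.

**Step 7**
Reactants: 8 racemic 2-{1-[3-(benzyloxy)-4-methoxyphenyl]-2-oxoethoxy}-3,4-dimethoxybenzaldehyde
Product: 9 2-[3-(benzyloxy)-4-methoxyphenyl]-7,8-dimethoxychromane-3,4-diol (racemic mixture of diastereomers)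
Conditions: SmI2 (2.5 equiv), t-BuOH (2.5 equiv), THF (0.01 M), slow addition of 8, −78 °C → rt
Reagents that add atoms: none
Why: Electron transfer from divalent samarium to the conjugated aryl aldehyde gives a samarium ketyl at C4, which adds to the carbonyl carbon of the adjacent α-aryloxy aldehyde (C3) while the oxophilic metal bridges both oxygens; a second electron transfer reduces the resulting alkoxy radical and t-BuOH protonates the trivalent samarium diolate. The closest known reaction type is the SmI2-mediated intramolecular pinacol coupling of 1,6-dialdehydes to six-membered cyclic 1,2-diols. Ring C (C4, C4a, C8a, O1, C2, C3) closes by 6-exo-trig attack of the C4 ketyl on the C3 carbonyl, whose oxygen stays outside the ring. The new centres C3 and C4 are set by the samarium chelate, which should favour the cis-3,4-diol, and their relation to C2 by the pseudo-equatorial preference of the ring B aryl group; none of this has to be selective, since C2, C3 and C4 all become sp2 in step 8. What the step does need is cyclisation in preference to intermolecular coupling, plain reduction and reductive loss of the α-aryloxy group, and this should be secured by the six-membered chelated transition state, high dilution with slow addition at −78 °C, the absence of HMPA, and initial reduction at the aryl aldehyde, whose ketyl has no β-leaving group.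

**Step 8**
Reactants: 9 2-[3-(benzyloxy)-4-methoxyphenyl]-7,8-dimethoxychromane-3,4-diol
Product: 11 2-[3-(benzyloxy)-4-methoxyphenyl]-3-hydroxy-7,8-dimethoxy-4H-chromen-4-one, via racemic chromane-3,4-dione 10 (not isolated)
Conditions: (COCl)2, DMSO, CH2Cl2, −78 °C; then Et3N, −78 °C → rt
Reagents that add atoms: none
Why: Swern oxidation activates both secondary hydroxyls as alkoxysulfonium salts before base is added, so the vicinal diol should go to the 1,2-diketone without C–C cleavage, and Et3N then enolises the diketone toward C2 to give the aromatic 4-pyranone with its hydrogen-bonded 3-hydroxyl, removing all three stereocentres.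

**Step 9**
Reactants: 11 2-[3-(benzyloxy)-4-methoxyphenyl]-3-hydroxy-7,8-dimethoxy-4H-chromen-4-one
Product: 12 2-[3-(benzyloxy)-4-methoxyphenyl]-3,7,8-trimethoxy-4H-chromen-4-one
Conditions: MeI, K2CO3, acetone, reflux
Reagents that add atoms: iodomethane, CI
Why: Williamson O-methylation of the acidic flavonol 3-hydroxyl is the standard way to 3-methoxyflavones and raises no selectivity question, because this is the only free hydroxyl while the ring B phenol is still benzylated.

**Step 10**
Reactants: 12 2-[3-(benzyloxy)-4-methoxyphenyl]-3,7,8-trimethoxy-4H-chromen-4-one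
Product: 13 diplotrin B (2-(3-hydroxy-4-methoxyphenyl)-3,7,8-trimethoxy-4H-chromen-4-one)
Conditions: H2 (1 atm), 10% Pd/C, EtOAc–MeOH, rt
Reagents that add atoms: none
Why: Catalytic hydrogenolysis cleaves the benzyl aryl ether to the 3'-phenol, while the tetrasubstituted C2=C3 bond of the aromatic pyranone should survive at ambient pressure and temperature.

**Compound list**

1 | 2-hydroxy-3,4-dimethoxybenzoic acid | COc1ccc(C(=O)O)c(O)c1OC | starting material
2 | methyl 2-hydroxy-3,4-dimethoxybenzoate | COC(=O)c1ccc(OC)c(OC)c1O | intermediate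
3 | [3-(benzyloxy)-4-methoxyphenyl]acetic acid | COc1ccc(CC(=O)O)cc1OCc1ccccc1 | starting material
4 | methyl [3-(benzyloxy)-4-methoxyphenyl]acetate | COC(=O)Cc1ccc(OC)c(OCc2ccccc2)c1 | intermediate
5 | methyl 2-[3-(benzyloxy)-4-methoxyphenyl]-2-diazoacetate | COC(=O)C(=[N+]=[N-])c1ccc(OC)c(OCc2ccccc2)c1 | intermediate
6 | methyl 2-{1-[3-(benzyloxy)-4-methoxyphenyl]-2-methoxy-2-oxoethoxy}-3,4-dimethoxybenzoate (racemic) | COC(=O)C(Oc1c(OC)c(OC)ccc1C(=O)OC)c1ccc(OC)c(OCc2ccccc2)c1 | intermediate
7 | 2-[3-(benzyloxy)-4-methoxyphenyl]-2-[6-(hydroxymethyl)-2,3-dimethoxyphenoxy]ethan-1-ol (racemic) | OCC(Oc1c(OC)c(OC)ccc1CO)c1ccc(OC)c(OCc2ccccc2)c1 | intermediate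
8 | 2-{1-[3-(benzyloxy)-4-methoxyphenyl]-2-oxoethoxy}-3,4-dimethoxybenzaldehyde (racemic) | COc1ccc(C=O)c(OC(C=O)c2ccc(OC)c(OCc3ccccc3)c2)c1OC | intermediate
9 | 2-[3-(benzyloxy)-4-methoxyphenyl]-7,8-dimethoxychromane-3,4-diol (racemic, mixture of diastereomers at C2, C3, C4) | COc1ccc(C2Oc3c(OC)c(OC)ccc3C(O)C2O)cc1OCc1ccccc1 | intermediate
10 | 2-[3-(benzyloxy)-4-methoxyphenyl]-7,8-dimethoxychromane-3,4-dione (racemic, not isolated) | COc1ccc(C2Oc3c(OC)c(OC)ccc3C(=O)C2=O)cc1OCc1ccccc1 | intermediate
11 | 2-[3-(benzyloxy)-4-methoxyphenyl]-3-hydroxy-7,8-dimethoxy-4H-chromen-4-one | COc1ccc(-c2oc3c(OC)c(OC)ccc3c(=O)c2O)cc1OCc1ccccc1 | intermediate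
12 | 2-[3-(benzyloxy)-4-methoxyphenyl]-3,7,8-trimethoxy-4H-chromen-4-one | COc1ccc(-c2oc3c(OC)c(OC)ccc3c(=O)c2OC)cc1OCc1ccccc1 | intermediate
13 | diplotrin B, 2-(3-hydroxy-4-methoxyphenyl)-3,7,8-trimethoxy-4H-chromen-4-one (achiral) | COc1ccc(-c2oc3c(OC)c(OC)ccc3c(=O)c2OC)cc1O | target

**Step count.** Total: 10 steps. Longest linear sequence: 9 steps (steps 2 to 10, from acid 3).

**Steps most likely to fail**

1. Step 7. The ether tether may be lost by reductive β-elimination of the aryloxide after over-reduction at the aliphatic aldehyde, molecules may couple with one another, or both aldehydes may simply be reduced without C–C bond formation. The fallback gives up the C3–C4 disconnection. It sets out from acid 1 and comes back at flavonol 11 by an Algar–Flynn–Oyamada sequence. Excess MeLi (THF, 0 °C, then TMSCl quench and aqueous acid) should convert 1 into 1-(2-hydroxy-3,4-dimethoxyphenyl)ethan-1-one F1. Claisen–Schmidt condensation of F1 with purchased 3-(benzyloxy)-4-methoxybenzaldehyde (COc1ccc(C=O)cc1OCc1ccccc1; KOH, EtOH, rt) should give (E)-3-[3-(benzyloxy)-4-methoxyphenyl]-1-(2-hydroxy-3,4-dimethoxyphenyl)prop-2-en-1-one F2. Alkaline H2O2 (NaOH, MeOH, 0 °C → rt) should then bring about oxidative cyclisation of this 2'-hydroxychalcone, which has no 6'-substituent, to 11.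

2. Step 4. The carbenoid may dimerise or may attack an electron-rich arene ring or adventitious water instead of the hindered, intramolecularly hydrogen-bonded phenol. The fallback makes the same ether by substitution. It sets out from diazo ester 5 and comes back at diester 6. HBr (33% in AcOH, CH2Cl2, −20 °C) should protonate the diazo carbon and deliver bromide with loss of N2, giving racemic methyl 2-bromo-2-[3-(benzyloxy)-4-methoxyphenyl]acetate F3. Williamson alkylation of phenol 2 with this activated benzylic bromide (K2CO3, acetone, rt to 50 °C, mild base to avoid Dieckmann closure) should then give 6.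

3. Step 8. The oxidation may stall at the ketol stage, the newly formed enol hydroxyl may be methylthiomethylated by excess activated DMSO, or the diol may fragment. The fallback separates oxidation from aromatisation. It sets out from diol 9 and comes back at flavonol 11. Activated MnO2 (CH2Cl2, rt) should oxidise only the benzylic C4 hydroxyl to give 2-[3-(benzyloxy)-4-methoxyphenyl]-3-hydroxy-7,8-dimethoxychroman-4-one F4 (racemic mixture of diastereomers). The classical dehydrogenation of dihydroflavonols (I2, KOAc, AcOH, heat) should then introduce the C2=C3 bond and give 11.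

**Further compounds**

F1 | step 7 | 1-(2-hydroxy-3,4-dimethoxyphenyl)ethan-1-one | CC(=O)c1ccc(OC)c(OC)c1O
F2 | step 7 | (E)-3-[3-(benzyloxy)-4-methoxyphenyl]-1-(2-hydroxy-3,4-dimethoxyphenyl)prop-2-en-1-one | COc1ccc(/C=C/C(=O)c2ccc(OC)c(OC)c2O)cc1OCc1ccccc1
F3 | step 4 | methyl 2-bromo-2-[3-(benzyloxy)-4-methoxyphenyl]acetate (racemic) | COC(=O)C(Br)c1ccc(OC)c(OCc2ccccc2)c1
F4 | step 8 | 2-[3-(benzyloxy)-4-methoxyphenyl]-3-hydroxy-7,8-dimethoxychroman-4-one (racemic mixture of diastereomers) | COc1ccc(C2Oc3c(OC)c(OC)ccc3C(=O)C2O)cc1OCc1ccccc1
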